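**Analysis of the target**

The target 28 is built from two 7-hydroxyflavan-3-ol units that share one aromatic ring. The catechol ring D is the 2-aryl group of the lower unit L (bonded through D1 to C2 of L) and also the 4-aryl group of the upper unit U (bonded through D6 to C4 of U); its hydroxyls sit on D3 and D4. Unit U has three contiguous stereocentres, (2R,3S,4R), in the all-equatorial 2,3-trans-3,4-trans arrangement: the 3,4-dihydroxyphenyl group on C2 and ring D on C4 are cis to each other and both trans to the 3-hydroxyl. Unit L has two, (2S,3S), in the 2,3-cis arrangement, which is the less stable one and cannot be reached by equilibration or by a cationic ring closure. Ring D separates the two sets of stereocentres, so neither can control the other and each needs its own source of absolute configuration. The seven phenolic hydroxyls (two of them air-sensitive catechols), the two benzylic C2–O1 bonds and the triarylmethane-type C4–H make the free skeleton sensitive to acid, base and oxidants, so all phenols must stay masked until a neutral last step. The hard part is the pair of adjacent C–C bonds on ring D, each to a hindered stereogenic heterocycle. The strategy rests on that pattern: D1 and D6 are neighbouring carbons, and the D3/D4 oxygens lie symmetrically to them, so the D1–D6 bond corresponds to the strained bond of a symmetrical 4,5-dioxygenated benzyne that can accept C4 of U as a nucleophile on one carbon and, after metalation of the other, C2 of L as an electrophile.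

**Retrosynthetic reasoning**

28 ⇐ 27. The last disconnection removes the seven benzyl ethers. A single protecting group is used for all phenols and for the 3-hydroxyl of L because it survives organomagnesium reagents, hydroboration, carbonate base at 110 °C and copper catalysis. All seven fall in one neutral hydrogenolysis, which spares the C2–O1 bonds and the catechols.

27 ⇐ 25 (through 26). The C3–O and C4–H bonds of U are cut together, leading back to the C3=C4 alkene of 25. The forward hydroboration–oxidation adds boron to C3 and hydrogen to C4 on the same face, away from the aryl group on C2, so two stereocentres are made from one and the all-equatorial pattern of U results directly. The gain is that C4 of U may be sp2 when it is joined to ring D, so it can be brought in as an alkenyl nucleophile, and only C2 of U has to be set beforehand.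

25 ⇐ 24. The pyran ring of L is opened at O1–C8a, not at O1–C2. Cutting the aryl–oxygen bond leaves C2 as a secondary carbinol whose C–O bond is untouched in the forward ring closure, so the syn-1,2-dioxygenated chain of 24 becomes the 2,3-cis ring of 25 with retention. Cutting O1–C2 would require a substitution at a para-alkoxybenzylic carbon, which ionises and would give the trans ring. The forward step is a copper-catalysed intramolecular O-arylation and needs a bromine ortho to the side chain on ring A of L.

24 ⇐ 6 + 8 + 19 (through 20, 21, 22 and 23). Both bonds from ring D to the two units, C4(U)–D6 and D1–C2(L), are cut in one operation. These are the only bonds that join three separately preparable, stereochemically independent pieces, and ring D then appears as the symmetrical aryne 22, for which no regiochemical question arises. The forward reaction must convert 6 into the alkenylmagnesium reagent 20, generate 22 from 8 by way of 21, let 20 add to 22, and let the new arylmagnesium reagent 23 add to aldehyde 19 under chelation control by the 2-benzyloxy group so that the carbinol forms syn. The gain is convergence: ring D costs one step and the longest branch is the one to 19.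

6 ⇐ 5 ⇐ 4. The C4–I bond is traced to the C4 carbonyl of flavanone 4 through hydrazone 5. This path to the alkenyl iodide runs through a cation at C4 and not through a C3 enolate, which would expel the ring oxygen and open the pyranone.

4 ⇐ 2 + 3; 2 ⇐ 1. The C2–aryl bond of 4 is cut to give chromone 2 and boronic acid 3. The forward rhodium-catalysed asymmetric conjugate addition sets C2 of U, the only stereocentre of that unit not derived from another. 2 is the benzyl ether of commercial 1.

8 ⇐ 7. The two C–Br bonds come from electrophilic bromination of 7; each ether oxygen directs para, which gives the 4,5-dibromo pattern needed for 22.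

19 ⇐ 18 ⇐ 17 ⇐ 15 + 12. The aldehyde is taken back to alcohol 18 and imide 17, whose bond between the glycolate carbon and the benzylic carbon is cut. The forward alkylation of enolate 16 (from 15) with 12 sets C3 of L under control of the auxiliary. 15 is made from 13 through 14, and 13 is released again in the reduction to 18. The oxygen on this carbon is benzylated from the start, so it is both the chelating group of the key step and the protected 3-hydroxyl of L.

12 ⇐ 11 ⇐ 10 ⇐ 9. The benzylic bromide comes from commercial 9 by benzylation, reduction and bromination; the aryl bromine of 9 is carried unchanged to the ring closure 24 → 25.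

**Alternatives that were turned down**

Alternative 1: Ring C of U is disconnected at O1–C2 and C3–C4 as a hetero-Diels–Alder reaction. In the forward sense the benzhydrol A1 (ring A phenol joined to ring D, which already carries unit L) is ionised to an ortho-quinone methide that adds to the enol acetate A2, giving A3, the 3-O-acetate of 27.
- For: the pyran ring and all three stereocentres of U form in one step, the 3-oxygen is already in place, and the (E)-geometry of A2 translates into the 2,3-trans relation. On end-game economy this is stronger than the chosen route, which needs a separate hydroboration.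
- Against: the only stereochemical information available to the planar quinone methide is the remote pair of centres in L, so the absolute sense of U relative to L is uncontrolled and both diastereomeric series should form. The 3,4-relation depends on endo/exo preference. The aryl and acetoxy groups of A2 polarise the alkene in opposite directions, so the regiochemistry is not assured. A1 still requires both ring D bonds to be made beforehand, so nothing is saved there.
- Comparison: the chosen strategy sets C2 of U by a catalyst, independently of L, and relays it to C3 and C4. It pays one extra step for that control.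

Alternative 2: Ring C of U is disconnected at the C3=C4 double bond by ring-closing metathesis. The diene A4 (an aryl allyl ether carrying the C2 stereocentre, and a 1,1-diarylethene joining ring A to ring D) would be closed with the second-generation Grubbs catalyst to A5, which is the same compound as 25.
- For: metathesis to a six-membered ring is a more predictable bond-forming event than a three-component aryne coupling, and from A5 the end game would be identical to steps 15 and 16.
- Against: the 1,1-diarylethene is a hindered, reluctant metathesis partner and would need forcing conditions. The ether stereocentre of A4 is benzylic and allylic at once, so it is prone to ionisation and, on heating, to aromatic Claisen rearrangement. A4 also has to be assembled linearly from a ring A–ring D diaryl ketone that already bears L.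
- Comparison: the chosen strategy reaches the same skeleton (24, then 25) by joining three fragments in one flask and carries the C2 stereocentre of U in a cyclic, non-ionising form. It gives up some predictability in the coupling step.

Alternative 3: Ring D itself is disconnected at D1–D2 and D5–D6. The alkyne A6, which links C2 of L to C4 of U, would react with the diene A7 under CoBr2(dppe), zinc and ZnI2, and the cyclohexa-1,4-diene would be aromatised with DDQ in the same flask to give A8.
- For: all five stereocentres would be in place before the last C–C bonds form, the symmetrical diene removes any regiochemical issue, the conditions are neutral, and the 3-oxygen of U is present from the start. In functional-group tolerance of the key step this is stronger than an organomagnesium cascade.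
- Against: A6 needs two sp–sp3 bonds to hindered stereogenic carbons (C2 of a 3-oxygenated chroman and C4 of a flavan), each a synthesis problem of its own. An internal alkyne flanked by two branched centres is a poor substrate for the cobalt cycloaddition. DDQ would meet several electron-rich benzylic C–H bonds. Ring D emerges as a bis(silyl ether), which adds a deprotection.
- Comparison: the chosen strategy takes ring D from 7 in one step and spends its effort on joining the pieces.

Key step: step 13

Assumption: the sense of induction of the rhodium–diene catalyst in step 2 is assigned by analogy with additions to cyclohex-2-enone, and the ligand antipode is exchanged if the first run shows the opposite sense; 24 and 25 may show slow rotation about the bond from C4 of the chromene to ring D, and the rotamers are treated as one compound.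

**Route**

Step 1
Reactants: 1 7-hydroxy-4H-chromen-4-one
Product: 2 7-(benzyloxy)-4H-chromen-4-one
Conditions: BnBr, K2CO3, DMF, rt
Reagents that add atoms: benzyl bromide, BrCc1ccccc1
Why: Williamson ether synthesis on the acidic 7-hydroxyl; carbonate is too weak a nucleophile to open the chromone ring.

Step 2
Reactants: 2 7-(benzyloxy)-4H-chromen-4-one; 3 [3,4-bis(benzyloxy)phenyl]boronic acid
Product: 4 (2S)-7-(benzyloxy)-2-[3,4-bis(benzyloxy)phenyl]-2,3-dihydro-4H-chromen-4-one
Conditions: [RhCl(C2H4)2]2 (2.5 mol %), (1S,4S)-2,5-diphenylbicyclo[2.2.2]octa-2,5-diene (5.5 mol %), aq KOH (0.2 equiv), 3 (2 equiv), dioxane/H2O 10:1, 30 °C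
Reagents that add atoms: none
Why: Rhodium-catalysed asymmetric conjugate addition (Hayashi–Miyaura reaction): the aryl–rhodium species inserts the C2=C3 bond and water protonates the rhodium enolate, the chiral diene choosing the face so that C2 should be S. A π-accepting diene ligand is used in place of a bisphosphine because the 7-alkoxychromone is a poor acceptor, and the low temperature should limit racemisation by reversible ring opening.

Step 3
Reactants: 4 (2S)-7-(benzyloxy)-2-[3,4-bis(benzyloxy)phenyl]-2,3-dihydro-4H-chromen-4-one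
Product: 5 hydrazone of 4 at C4 (C=N geometry not defined)
Conditions: N2H4·H2O (10 equiv), EtOH, 60 °C
Reagents that add atoms: hydrazine (as the hydrate), NN
Why: Hydrazone condensation; the large excess of hydrazine should suppress azine formation, and the moderate temperature without added base should keep the pyranone ring closed.

Step 4
Reactants: 5 hydrazone of 4
Product: 6 (2S)-7-(benzyloxy)-2-[3,4-bis(benzyloxy)phenyl]-4-iodo-2H-chromene
Conditions: I2 (2.2 equiv), 1,1,3,3-tetramethylguanidine (6 equiv), THF, 0 °C to rt, then 60 °C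
Reagents that add atoms: iodine, II
Why: Barton vinyl iodide synthesis: iodine oxidises the hydrazone to the diazo compound, iodination and loss of N2 give an α-iodo benzylic cation, and loss of the C3 proton gives the alkenyl iodide. No C3 carbanion is formed, so the aryloxide is not expelled and C2 is untouched.

Step 5
Reactants: 7 1,2-bis(benzyloxy)benzene
Product: 8 1,2-bis(benzyloxy)-4,5-dibromobenzene
Conditions: Br2 (2.1 equiv), NaOAc, AcOH/CH2Cl2, 0 °C to rt
Reagents that add atoms: bromine, BrBr
Why: Electrophilic aromatic bromination; each ether oxygen directs para, so the bromines enter at C4 and C5, and NaOAc takes up HBr to protect the benzyl ethers.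

Step 6
Reactants: 9 2-bromo-4-hydroxybenzaldehyde
Product: 10 4-(benzyloxy)-2-bromobenzaldehyde
Conditions: BnBr, K2CO3, DMF, rt
Reagents that add atoms: benzyl bromide, BrCc1ccccc1
Why: Williamson ether synthesis on the phenol; the aldehyde and aryl bromide are inert.

Step 7
Reactants: 10 4-(benzyloxy)-2-bromobenzaldehyde
Product: 11 [4-(benzyloxy)-2-bromophenyl]methanol
Conditions: NaBH4, MeOH/THF, 0 °C
Reagents that add atoms: none
Why: Hydride reduction of the aldehyde; aryl bromide and benzyl ether are not affected.

Step 8
Reactants: 11 [4-(benzyloxy)-2-bromophenyl]methanol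
Product: 12 4-(benzyloxy)-2-bromo-1-(bromomethyl)benzene
Conditions: PBr3, CH2Cl2, 0 °C
Reagents that add atoms: phosphorus tribromide, BrP(Br)Br
Why: Conversion of the benzylic alcohol into the bromide through its phosphite ester; the para-alkoxybenzyl bromide is labile and is used at once.

Step 9
Reactants: 13 (4R)-4-benzyl-1,3-oxazolidin-2-one
Product: 15 (4R)-4-benzyl-3-[2-(benzyloxy)acetyl]-1,3-oxazolidin-2-one, via lithium oxazolidinide 14 (not isolated)
Conditions: n-BuLi, THF, −78 °C; BnOCH2COCl, −78 to 0 °C
Reagents that add atoms: 2-(benzyloxy)acetyl chloride, O=C(Cl)COCc1ccccc1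
Why: N-acylation of the lithiated oxazolidinone with the acid chloride, the standard entry to glycolate imides.

Step 10
Reactants: 15 (4R)-4-benzyl-3-[2-(benzyloxy)acetyl]-1,3-oxazolidin-2-one; 12 4-(benzyloxy)-2-bromo-1-(bromomethyl)benzene
Product: 17 (4R)-4-benzyl-3-[(2S)-2-(benzyloxy)-3-[4-(benzyloxy)-2-bromophenyl]propanoyl]-1,3-oxazolidin-2-one, via sodium enolate 16 (not isolated)
Conditions: NaN(SiMe3)2, THF, −78 °C; 12, −78 to −40 °C
Reagents that add atoms: none
Why: Evans-type glycolate alkylation: the sodium-chelated (Z)-enolate 16 is shielded on one face by the 4-benzyl group, so 12 enters from the other face and the (R)-auxiliary should give the (S) centre that becomes C3 of L.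

Step 11
Reactants: 17 (4R)-4-benzyl-3-[(2S)-2-(benzyloxy)-3-[4-(benzyloxy)-2-bromophenyl]propanoyl]-1,3-oxazolidin-2-one
Product: 18 (2S)-2-(benzyloxy)-3-[4-(benzyloxy)-2-bromophenyl]propan-1-ol
Conditions: LiBH4, MeOH (1.2 equiv), THF, 0 °C
Reagents that add atoms: none
Why: Reductive cleavage of the imide: hydride attacks the exocyclic acyl carbonyl and releases the auxiliary, without epimerisation and without touching the aryl bromide.

Step 12
Reactants: 18 (2S)-2-(benzyloxy)-3-[4-(benzyloxy)-2-bromophenyl]propan-1-ol
Product: 19 (2S)-2-(benzyloxy)-3-[4-(benzyloxy)-2-bromophenyl]propanal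
Conditions: Dess–Martin periodinane, CH2Cl2, 0 °C to rt; used crude
Reagents that add atoms: none
Why: Dess–Martin oxidation under neutral, non-basic conditions, chosen so that the configurationally labile α-alkoxy aldehyde should not epimerise; it is used directly in step 13.

Step 13
Reactants: 6 (2S)-7-(benzyloxy)-2-[3,4-bis(benzyloxy)phenyl]-4-iodo-2H-chromene; 8 1,2-bis(benzyloxy)-4,5-dibromobenzene; 19 (2S)-2-(benzyloxy)-3-[4-(benzyloxy)-2-bromophenyl]propanal
Product: 24 (1S,2S)-2-(benzyloxy)-3-[4-(benzyloxy)-2-bromophenyl]-1-{4,5-bis(benzyloxy)-2-[(2S)-7-(benzyloxy)-2-[3,4-bis(benzyloxy)phenyl]-2H-chromen-4-yl]phenyl}propan-1-ol, via alkenylmagnesium chloride 20 (not isolated), via 2-bromoarylmagnesium chloride 21 (not isolated), via 4,5-bis(benzyloxy)benzyne 22 (not isolated), via ortho-alkenylarylmagnesium chloride 23 (not isolated)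
Conditions: 6 (1.2 equiv), i-PrMgCl·LiCl, THF, −20 to 0 °C; 8 (1.0 equiv), i-PrMgCl·LiCl, THF, −15 °C, added slowly to the first solution at 40 °C; then at −78 °C into 19 (1.5 equiv), MgBr2·OEt2, CH2Cl2, −78 to −40 °C; aq NH4Cl
Reagents that add atoms: none
Why: Halogen–magnesium exchange with i-PrMgCl·LiCl turns 6 into the alkenyl Grignard reagent 20 and, in a separate flask at −15 °C, 8 into the ortho-bromoaryl Grignard reagent 21, which is stable at that temperature. When 21 is fed slowly into warm 20 it loses MgBrCl to give aryne 22, whose strained bond is attacked by the sp2 carbon of 20 (carbomagnesiation), so that C4 of the chromene ends on one aryne carbon and magnesium on its neighbour (23). The closest known reaction type is the one-flask addition of aryl and alkenyl Grignard reagents to arynes made from ortho-dihaloarenes, followed by capture of the new ortho-substituted aryl Grignard reagent by an electrophile, as used for 2-biarylphosphines and meta-terphenyls. Because 22 is symmetrical either carbon gives the same product, and because 23 is flanked by the bulky chromenyl group it should add to further aryne more slowly than 20. The cold solution of 23 is then run into 19 precomplexed with MgBr2·OEt2 in CH2Cl2; magnesium bridges the aldehyde oxygen and the 2-benzyloxy oxygen in a five-membered chelate (Cram chelate model) and the aryl group enters from the face opposite the arylmethyl substituent, which should set the new carbinol centre S, syn to the benzyloxy group. No ring is closed. The step needs chemoselectivity (the aryne must meet 20 and never 19, secured by adding the aldehyde only after 21 is consumed), diastereoselectivity at the carbinol (secured by the chelating 2-benzyloxy group and the non-coordinating cosolvent) and survival of the aryl bromide of 19, which should not exchange with an arylmagnesium halide at −78 °C.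

Step 14
Reactants: 24 (1S,2S)-2-(benzyloxy)-3-[4-(benzyloxy)-2-bromophenyl]-1-{4,5-bis(benzyloxy)-2-[(2S)-7-(benzyloxy)-2-[3,4-bis(benzyloxy)phenyl]-2H-chromen-4-yl]phenyl}propan-1-ol
Product: 25 (2S)-7-(benzyloxy)-2-[3,4-bis(benzyloxy)phenyl]-4-{4,5-bis(benzyloxy)-2-[(2S,3S)-3,7-bis(benzyloxy)-3,4-dihydro-2H-chromen-2-yl]phenyl}-2H-chromene
Conditions: CuI (20 mol %), 1,10-phenanthroline (40 mol %), Cs2CO3 (2 equiv), toluene, 110 °C
Reagents that add atoms: none
Why: Copper-catalysed intramolecular Ullmann-type O-arylation of the secondary alkoxide by the ortho-bromoarene closes the six-membered pyran ring of L. The carbinol C–O bond is not broken, so the syn carbinol becomes the 2,3-cis ring with retention.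

Step 15
Reactants: 25 (2S)-7-(benzyloxy)-2-[3,4-bis(benzyloxy)phenyl]-4-{4,5-bis(benzyloxy)-2-[(2S,3S)-3,7-bis(benzyloxy)-3,4-dihydro-2H-chromen-2-yl]phenyl}-2H-chromene
Product: 27 (2R,3S,4R)-7-(benzyloxy)-2-[3,4-bis(benzyloxy)phenyl]-4-{4,5-bis(benzyloxy)-2-[(2S,3S)-3,7-bis(benzyloxy)-3,4-dihydro-2H-chromen-2-yl]phenyl}-3,4-dihydro-2H-chromen-3-ol, via C3-alkylborane 26 (not isolated)
Conditions: BH3·THF (excess), THF, 0 °C to rt; then aq NaOH, H2O2, 0 °C to rt
Reagents that add atoms: hydrogen peroxide, OO
Why: Hydroboration–oxidation: boron adds to C3, the less substituted carbon, and hydrogen to the diaryl-substituted C4 in a syn addition on the face away from the C2 aryl group, as with simpler flav-3-enes. Oxidation with retention should give the 3-hydroxyl trans to both aryl groups.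

Step 16
Reactants: 27 (2R,3S,4R)-7-(benzyloxy)-2-[3,4-bis(benzyloxy)phenyl]-4-{4,5-bis(benzyloxy)-2-[(2S,3S)-3,7-bis(benzyloxy)-3,4-dihydro-2H-chromen-2-yl]phenyl}-3,4-dihydro-2H-chromen-3-ol
Product: 28 (2R,3S,4R)-4-{2-[(2S,3S)-3,7-dihydroxy-3,4-dihydro-2H-chromen-2-yl]-4,5-dihydroxyphenyl}-2-(3,4-dihydroxyphenyl)-3,4-dihydro-2H-chromene-3,7-diol
Conditions: H2 (1 atm), Pd(OH)2 on carbon, THF/MeOH, rt; filtration under argon
Reagents that add atoms: none
Why: Hydrogenolysis of the seven O-benzyl groups under neutral conditions; the cyclic benzylic C2–O1 bonds are cleaved much more slowly than benzyl ethers, so the reaction is stopped when hydrogen uptake ends.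

**Compound list**

1 | 7-hydroxy-4H-chromen-4-one | O=c1ccoc2cc(O)ccc12 | starting material
2 | 7-(benzyloxy)-4H-chromen-4-one | O=c1ccoc2cc(OCc3ccccc3)ccc12 | intermediate
3 | [3,4-bis(benzyloxy)phenyl]boronic acid | OB(O)c1ccc(OCc2ccccc2)c(OCc2ccccc2)c1 | starting material
4 | (2S)-7-(benzyloxy)-2-[3,4-bis(benzyloxy)phenyl]-2,3-dihydro-4H-chromen-4-one | O=C1C[C@@H](c2ccc(OCc3ccccc3)c(OCc3ccccc3)c2)Oc2cc(OCc3ccccc3)ccc12 | intermediate
5 | hydrazone of 4 at C4 (C=N geometry not defined) | NN=C1C[C@@H](c2ccc(OCc3ccccc3)c(OCc3ccccc3)c2)Oc2cc(OCc3ccccc3)ccc12 | intermediate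
6 | (2S)-7-(benzyloxy)-2-[3,4-bis(benzyloxy)phenyl]-4-iodo-2H-chromene | IC1=C[C@@H](c2ccc(OCc3ccccc3)c(OCc3ccccc3)c2)Oc2cc(OCc3ccccc3)ccc12 | intermediate
7 | 1,2-bis(benzyloxy)benzene | c1ccc(OCc2ccccc2)c(OCc2ccccc2)c1 | starting material
8 | 1,2-bis(benzyloxy)-4,5-dibromobenzene | Brc1cc(OCc2ccccc2)c(OCc2ccccc2)cc1Br | intermediate
9 | 2-bromo-4-hydroxybenzaldehyde | O=Cc1ccc(O)cc1Br | starting material
10 | 4-(benzyloxy)-2-bromobenzaldehyde | O=Cc1ccc(OCc2ccccc2)cc1Br | intermediate
11 | [4-(benzyloxy)-2-bromophenyl]methanol | OCc1ccc(OCc2ccccc2)cc1Br | intermediate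
12 | 4-(benzyloxy)-2-bromo-1-(bromomethyl)benzene | BrCc1ccc(OCc2ccccc2)cc1Br | intermediate
13 | (4R)-4-benzyl-1,3-oxazolidin-2-one | O=C1N[C@H](Cc2ccccc2)CO1 | starting material
14 | N-lithio derivative of 13 | [Li]N1[C@H](Cc2ccccc2)COC1=O | intermediate
15 | (4R)-4-benzyl-3-[2-(benzyloxy)acetyl]-1,3-oxazolidin-2-one | O=C(COCc1ccccc1)N1[C@H](Cc2ccccc2)COC1=O | intermediate
16 | sodium (Z)-enolate of 15 | [Na]O/C(=C\OCc1ccccc1)N1[C@H](Cc2ccccc2)COC1=O | intermediate
17 | (4R)-4-benzyl-3-[(2S)-2-(benzyloxy)-3-[4-(benzyloxy)-2-bromophenyl]propanoyl]-1,3-oxazolidin-2-one | O=C([C@@H](OCc1ccccc1)Cc1ccc(OCc2ccccc2)cc1Br)N1[C@H](Cc2ccccc2)COC1=O | intermediate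
18 | (2S)-2-(benzyloxy)-3-[4-(benzyloxy)-2-bromophenyl]propan-1-ol | OC[C@@H](OCc1ccccc1)Cc1ccc(OCc2ccccc2)cc1Br | intermediate
19 | (2S)-2-(benzyloxy)-3-[4-(benzyloxy)-2-bromophenyl]propanal | O=C[C@@H](OCc1ccccc1)Cc1ccc(OCc2ccccc2)cc1Br | intermediate
20 | [(2S)-7-(benzyloxy)-2-[3,4-bis(benzyloxy)phenyl]-2H-chromen-4-yl]magnesium chloride (LiCl complex) | Cl[Mg]C1=C[C@@H](c2ccc(OCc3ccccc3)c(OCc3ccccc3)c2)Oc2cc(OCc3ccccc3)ccc12 | intermediate
21 | [4,5-bis(benzyloxy)-2-bromophenyl]magnesium chloride (LiCl complex) | Cl[Mg]c1cc(OCc2ccccc2)c(OCc2ccccc2)cc1Br | intermediate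
22 | 4,5-bis(benzyloxy)benzyne | C1(OCc2ccccc2)=CC#CC=C1OCc1ccccc1 | intermediate
23 | {4,5-bis(benzyloxy)-2-[(2S)-7-(benzyloxy)-2-[3,4-bis(benzyloxy)phenyl]-2H-chromen-4-yl]phenyl}magnesium chloride | Cl[Mg]c1cc(OCc2ccccc2)c(OCc2ccccc2)cc1C1=C[C@@H](c2ccc(OCc3ccccc3)c(OCc3ccccc3)c2)Oc2cc(OCc3ccccc3)ccc12 | intermediate
24 | (1S,2S)-2-(benzyloxy)-3-[4-(benzyloxy)-2-bromophenyl]-1-{4,5-bis(benzyloxy)-2-[(2S)-7-(benzyloxy)-2-[3,4-bis(benzyloxy)phenyl]-2H-chromen-4-yl]phenyl}propan-1-ol | C(c1ccccc1)Oc1ccc(C[C@H](OCc4ccccc4)[C@@H](O)c2cc(OCc4ccccc4)c(OCc4ccccc4)cc2C2=C[C@@H](c3ccc(OCc4ccccc4)c(OCc4ccccc4)c3)Oc3cc(OCc4ccccc4)ccc23)c(Br)c1 | intermediate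
25 | (2S)-7-(benzyloxy)-2-[3,4-bis(benzyloxy)phenyl]-4-{4,5-bis(benzyloxy)-2-[(2S,3S)-3,7-bis(benzyloxy)-3,4-dihydro-2H-chromen-2-yl]phenyl}-2H-chromene | C(c1ccccc1)Oc1ccc2c(c1)O[C@@H](c1cc(OCc4ccccc4)c(OCc4ccccc4)cc1C1=C[C@@H](c3ccc(OCc4ccccc4)c(OCc4ccccc4)c3)Oc3cc(OCc4ccccc4)ccc13)[C@@H](OCc4ccccc4)C2 | intermediate
26 | C3-alkylborane corresponding to 27 (BH2 in place of the 3-hydroxyl of U, same spatial arrangement) | C(c1ccccc1)Oc1ccc2c(c1)O[C@@H](c1cc(OCc4ccccc4)c(OCc4ccccc4)cc1[C@@H]1c3ccc(OCc4ccccc4)cc3O[C@H](c3ccc(OCc4ccccc4)c(OCc4ccccc4)c3)[C@H]1B)[C@@H](OCc4ccccc4)C2 | intermediate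
27 | (2R,3S,4R)-7-(benzyloxy)-2-[3,4-bis(benzyloxy)phenyl]-4-{4,5-bis(benzyloxy)-2-[(2S,3S)-3,7-bis(benzyloxy)-3,4-dihydro-2H-chromen-2-yl]phenyl}-3,4-dihydro-2H-chromen-3-ol | C(c1ccccc1)Oc1ccc2c(c1)O[C@@H](c1cc(OCc4ccccc4)c(OCc4ccccc4)cc1[C@@H]1c3ccc(OCc4ccccc4)cc3O[C@H](c3ccc(OCc4ccccc4)c(OCc4ccccc4)c3)[C@H]1O)[C@@H](OCc4ccccc4)C2 | intermediate
28 | (2R,3S,4R)-4-{2-[(2S,3S)-3,7-dihydroxy-3,4-dihydro-2H-chromen-2-yl]-4,5-dihydroxyphenyl}-2-(3,4-dihydroxyphenyl)-3,4-dihydro-2H-chromene-3,7-diol | Oc1ccc2c(c1)O[C@@H](c1cc(O)c(O)cc1[C@@H]1c3ccc(O)cc3O[C@H](c3ccc(O)c(O)c3)[C@H]1O)[C@@H](O)C2 | target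

**Step count and risks**

Total: 16 steps. Longest linear sequence: 10 steps (steps 6, 7, 8, 10, 11, 12, 13, 14, 15 and 16, from 9).

Step 13 (key step). Three things are most likely to go wrong.
- Aryne 22 discriminates poorly between organomagnesium species, so addition of 21 or of 23 to 22 may compete with the wanted addition of 20 and lead to oligoarylation.
- Any 20 or 21 left over consumes aldehyde.
- The hindered aryl reagent 23 may deprotonate the α-alkoxy aldehyde instead of adding to it, or chelation control may be eroded by the THF carried over.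

Fallback: a stepwise construction that sets out from 8 and 6 and comes back at 24.
- 8 is converted, through 21 at −15 °C and B(OMe)3 followed by aqueous acid, into [4,5-bis(benzyloxy)-2-bromophenyl]boronic acid F1.
- Suzuki–Miyaura coupling of F1 with 6 (Pd(PPh3)4, aq Na2CO3, 1,2-dimethoxyethane, 70 °C; the alkenyl iodide should react much faster than either aryl bromide) gives (2S)-4-[4,5-bis(benzyloxy)-2-bromophenyl]-7-(benzyloxy)-2-[3,4-bis(benzyloxy)phenyl]-2H-chromene F2.
- Bromine–lithium exchange (n-BuLi, THF, −78 °C) and transmetalation with MgBr2·OEt2 give the arylmagnesium bromide F3, the bromide analogue of 23, which is added to 19 under the chelating conditions of step 13 to give 24.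

Step 2. Insertion into the electron-rich chromone may be slow, so protodeboronation of 3 competes. Reversible opening of the pyranone under the basic aqueous conditions may erode the enantiomeric purity, and the sense of induction is assigned only by analogy.
Fallback, from 2 and 3 back to 4: the achiral catalyst [Rh(OH)(cod)]2 in dioxane/H2O gives racemic 7-(benzyloxy)-2-[3,4-bis(benzyloxy)phenyl]-2,3-dihydro-4H-chromen-4-one F4, which is resolved by preparative chromatography on a chiral stationary phase to give 4.

Step 4 (with step 3). Ring opening of the flavanone by hydrazine (retro-oxa-Michael addition followed by pyrazoline formation) may compete with hydrazone formation, elimination of a geminal diiodide may be incomplete, and the 4-iodo-2H-chromene may ionise at C2 on silica.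
Fallback, from 4 back to 6:
- Enol triflation without an enolate (Tf2O, 2,6-di-tert-butyl-4-methylpyridine, CH2Cl2) gives (2S)-7-(benzyloxy)-2-[3,4-bis(benzyloxy)phenyl]-2H-chromen-4-yl trifluoromethanesulfonate F5.
- Stannylation (Pd(PPh3)4, (Me3Sn)2, LiCl, dioxane, 80 °C) gives the 4-(trimethylstannyl)-2H-chromene F6.
- Iododestannylation (I2, CH2Cl2, 0 °C) gives 6.

Step 14. Coupling at the hindered secondary alkoxide may be slow. During long heating the caesium alkoxide may deprotonate the doubly activated C2–H of the flav-3-ene, leading to migration of the double bond or loss of configuration at C2 of U. Copper-mediated dehydrogenation of the benzylic alkoxide with loss of bromine is a further risk.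
Fallback, from 24 back to 27, with the order of the two steps exchanged:
- 24 is first hydroborated and oxidised as in step 15 to the open-chain diol F7, the 2,3-trans-3,4-trans flavan-3-ol corresponding to 24, in which the chromene is saturated and no longer base-sensitive.
- The pyran ring is then closed by palladium instead of copper catalysis (Pd(OAc)2, 2-(di-tert-butylphosphino)-1,1'-binaphthyl, Cs2CO3, toluene, 70 °C; zerovalent palladium inserts into the C–Br bond and the alkoxide is delivered by reductive elimination, with retention at the carbinol), giving 27.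

Step 15. The ortho substituent of ring D lies over one face of the alkene. If rotation about the C4–ring D bond is slow, part of the material may present only the face syn to the C2 aryl group to the borane, which would lower the facial selectivity and the rate.
Fallback, from 6 and 8 (by way of F1 and F2 of the fallback to step 13) back to 28; the hydroboration is moved to a stage where ring D carries only bromine next to the alkene:
- F2 is hydroborated and oxidised to the 2,3-trans-3,4-trans 4-[4,5-bis(benzyloxy)-2-bromophenyl]flavan-3-ol F8.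
- F8 is benzylated (NaH, BnBr, DMF) to F9.
- Bromine–lithium exchange (n-BuLi, THF, −78 °C) and MgBr2·OEt2 give the arylmagnesium bromide F10, which adds to 19 under chelation control to give the open-chain carbinol F11.
- The copper-catalysed ring closure of step 14 gives the octa-O-benzyl ether F12 of the target, and hydrogenolysis as in step 16 gives 28.

**Further compounds**

F1 | step 13 | [4,5-bis(benzyloxy)-2-bromophenyl]boronic acid | OB(O)c1cc(OCc2ccccc2)c(OCc2ccccc2)cc1Br
F2 | step 13 | (2S)-4-[4,5-bis(benzyloxy)-2-bromophenyl]-7-(benzyloxy)-2-[3,4-bis(benzyloxy)phenyl]-2H-chromene | Brc1cc(OCc2ccccc2)c(OCc2ccccc2)cc1C1=C[C@@H](c2ccc(OCc3ccccc3)c(OCc3ccccc3)c2)Oc2cc(OCc3ccccc3)ccc12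
F3 | step 13 | {4,5-bis(benzyloxy)-2-[(2S)-7-(benzyloxy)-2-[3,4-bis(benzyloxy)phenyl]-2H-chromen-4-yl]phenyl}magnesium bromide | Br[Mg]c1cc(OCc2ccccc2)c(OCc2ccccc2)cc1C1=C[C@@H](c2ccc(OCc3ccccc3)c(OCc3ccccc3)c2)Oc2cc(OCc3ccccc3)ccc12
F4 | step 2 | racemic 7-(benzyloxy)-2-[3,4-bis(benzyloxy)phenyl]-2,3-dihydro-4H-chromen-4-one | O=C1CC(c2ccc(OCc3ccccc3)c(OCc3ccccc3)c2)Oc2cc(OCc3ccccc3)ccc12
F5 | step 4 | (2S)-7-(benzyloxy)-2-[3,4-bis(benzyloxy)phenyl]-2H-chromen-4-yl trifluoromethanesulfonate | FC(F)(F)S(=O)(=O)OC1=C[C@@H](c2ccc(OCc3ccccc3)c(OCc3ccccc3)c2)Oc2cc(OCc3ccccc3)ccc12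
F6 | step 4 | (2S)-7-(benzyloxy)-2-[3,4-bis(benzyloxy)phenyl]-4-(trimethylstannyl)-2H-chromene | C[Sn](C)(C)C1=C[C@@H](c2ccc(OCc3ccccc3)c(OCc3ccccc3)c2)Oc2cc(OCc3ccccc3)ccc12
F7 | step 14 | open-chain diol: 24 with the chromene converted into the 2,3-trans-3,4-trans flavan-3-ol | C(c1ccccc1)Oc1ccc(C[C@H](OCc4ccccc4)[C@@H](O)c2cc(OCc4ccccc4)c(OCc4ccccc4)cc2[C@@H]2c3ccc(OCc4ccccc4)cc3O[C@H](c3ccc(OCc4ccccc4)c(OCc4ccccc4)c3)[C@H]2O)c(Br)c1
F8 | step 15 | 2,3-trans-3,4-trans 4-[4,5-bis(benzyloxy)-2-bromophenyl]-7-(benzyloxy)-2-[3,4-bis(benzyloxy)phenyl]-3,4-dihydro-2H-chromen-3-ol, configured as unit U | Brc1cc(OCc2ccccc2)c(OCc2ccccc2)cc1[C@@H]1c3ccc(OCc2ccccc2)cc3O[C@H](c3ccc(OCc2ccccc2)c(OCc2ccccc2)c3)[C@H]1O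
F9 | step 15 | 3-O-benzyl ether of F8 | Brc1cc(OCc2ccccc2)c(OCc2ccccc2)cc1[C@@H]1c3ccc(OCc2ccccc2)cc3O[C@H](c3ccc(OCc2ccccc2)c(OCc2ccccc2)c3)[C@H]1OCc1ccccc1
F10 | step 15 | arylmagnesium bromide from F9 (MgBr in place of the ring D bromine) | Br[Mg]c1cc(OCc2ccccc2)c(OCc2ccccc2)cc1[C@@H]1c3ccc(OCc2ccccc2)cc3O[C@H](c3ccc(OCc2ccccc2)c(OCc2ccccc2)c3)[C@H]1OCc1ccccc1
F11 | step 15 | open-chain syn carbinol from F10 and 19 (octa-O-benzyl, aryl bromide retained) | C(c1ccccc1)Oc1ccc(C[C@H](OCc4ccccc4)[C@@H](O)c2cc(OCc4ccccc4)c(OCc4ccccc4)cc2[C@@H]2c3ccc(OCc4ccccc4)cc3O[C@H](c3ccc(OCc4ccccc4)c(OCc4ccccc4)c3)[C@H]2OCc2ccccc2)c(Br)c1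
F12 | step 15 | octa-O-benzyl ether of 28 | C(c1ccccc1)Oc1ccc2c(c1)O[C@@H](c1cc(OCc4ccccc4)c(OCc4ccccc4)cc1[C@@H]1c3ccc(OCc4ccccc4)cc3O[C@H](c3ccc(OCc4ccccc4)c(OCc4ccccc4)c3)[C@H]1OCc1ccccc1)[C@@H](OCc4ccccc4)C2
A1 | alternative 1 | 5-(benzyloxy)-2-[{4,5-bis(benzyloxy)-2-[(2S,3S)-3,7-bis(benzyloxy)-3,4-dihydro-2H-chromen-2-yl]phenyl}(hydroxy)methyl]phenol (carbinol configuration not defined) | Oc1cc(OCc2ccccc2)ccc1C(O)c1cc(OCc2ccccc2)c(OCc2ccccc2)cc1[C@@H]1Oc2cc(OCc3ccccc3)ccc2C[C@@H]1OCc1ccccc1
A2 | alternative 1 | (E)-2-[3,4-bis(benzyloxy)phenyl]ethenyl acetate | CC(=O)O/C=C/c1ccc(OCc2ccccc2)c(OCc2ccccc2)c1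
A3 | alternative 1 | 3-O-acetate of 27 | C(c1ccccc1)Oc1ccc2c(c1)O[C@@H](c1cc(OCc4ccccc4)c(OCc4ccccc4)cc1[C@@H]1c3ccc(OCc4ccccc4)cc3O[C@H](c3ccc(OCc4ccccc4)c(OCc4ccccc4)c3)[C@H]1OC(C)=O)[C@@H](OCc4ccccc4)C2
A4 | alternative 2 | diene: 1-aryl-allyl ether of the ring A phenol whose ortho carbon bears the 1-(ring D)ethenyl group, ring D carrying the benzylated unit L | C=C[C@@H](c1ccc(OCc2ccccc2)c(OCc2ccccc2)c1)Oc1cc(OCc2ccccc2)ccc1C(=C)c1cc(OCc2ccccc2)c(OCc2ccccc2)cc1[C@@H]1Oc2cc(OCc3ccccc3)ccc2C[C@@H]1OCc1ccccc1
A5 | alternative 2 | 4-arylflav-3-ene identical with 25 | C(c1ccccc1)Oc1ccc2c(c1)O[C@@H](c1cc(OCc4ccccc4)c(OCc4ccccc4)cc1C1=C[C@@H](c3ccc(OCc4ccccc4)c(OCc4ccccc4)c3)Oc3cc(OCc4ccccc4)ccc13)[C@@H](OCc4ccccc4)C2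
A6 | alternative 3 | alkyne linking C2 of the benzylated chroman of L to C4 of the benzylated flavan of U | C(#C[C@@H]1Oc2cc(OCc3ccccc3)ccc2C[C@@H]1OCc1ccccc1)[C@@H]1c2ccc(OCc3ccccc3)cc2O[C@H](c2ccc(OCc3ccccc3)c(OCc3ccccc3)c2)[C@H]1OCc1ccccc1
A7 | alternative 3 | 2,3-bis(tert-butyldimethylsilyloxy)buta-1,3-diene | C=C(O[Si](C)(C)C(C)(C)C)C(=C)O[Si](C)(C)C(C)(C)C
A8 | alternative 3 | hexa-O-benzyl ether of 28 with ring D as its bis(tert-butyldimethylsilyl) ether | C(c1ccccc1)Oc1ccc2c(c1)O[C@@H](c1cc(O[Si](C)(C)C(C)(C)C)c(O[Si](C)(C)C(C)(C)C)cc1[C@@H]1c3ccc(OCc4ccccc4)cc3O[C@H](c3ccc(OCc4ccccc4)c(OCc4ccccc4)c3)[C@H]1OCc4ccccc4)[C@@H](OCc4ccccc4)C2
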